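A slow feed looks as if it guards the complex with one exchanged from further exchange, but a yield read without the starting complex left beside it says nothing of that.

| setting | Monday's | Saturday's | Thursday's | Wednesday's |
|---|---|---|---|---|
| starting complex | 0.050 M | 0.050 M (fed, over 3.0 min) | 0.050 M | 0.050 M |
| incoming ligand | 0.900 equiv (fed, over 3.0 min) | 0.900 equiv | 0.900 equiv (in portions, 5, over 3.0 min) | 0.900 equiv |
| leaving ligand | 5.00 equiv | 5.00 equiv | 5.00 equiv | 5.00 equiv |
| protic impurity | 1.00 mM | 1.00 mM | 1.00 mM | 1.00 mM |
| time | 4.0 min | 4.0 min | 4.0 min | 4.0 min |
| remark | all else is in the flask from the start; the feed brings no volume worth counting | all else is in the flask from the start; the feed brings no volume worth counting | first portion at the start, last at 3.0 min | everything together at the start |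

    starting complex + incoming ligand ⇌ leaving ligand + complex with one exchanged (K1 = 180, k1 = 0.069 /M/s)
    complex with one exchanged + incoming ligand ⇌ leaving ligand + complex with two exchanged (K2 = 9.7, k2 = 0.0082 /M/s)
    complex with two exchanged + incoming ligand ⇌ leaving ligand + complex with three exchanged (K3 = 25, k3 = 0.23 /M/s)
    leaving ligand → by-product carried off (k4 = 0.15 /s)
    protic impurity + incoming ligand → quenched reagent (k5 = 1.5 /M/s)

- the flask that comes out highest in amount of complex with one exchanged, in percent of the starting complex charged, or "all alike" when all lie within 1.5 percentage points (Monday's / Saturday's / Thursday's / Wednesday's / all alike)
- complex with one exchanged at the end, in percent of the starting complex charged, Monday's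
- complex with one exchanged at the end, in percent of the starting complex charged, Saturday's
- complex with one exchanged at the end, in percent of the starting complex charged, Thursday's
- complex with one exchanged at the end, in percent of the starting complex charged, Wednesday's

**Seconds.** Leaving ligand goes off with a half-life of 4.62 s, far shorter than the 4.0 min of the run, so the reckoning drops the ways back.

**First minute.** In Wednesday's flask the protic impurity has a half-life of 0.17 min, shorter than the run, so it takes 1.00 mM from the incoming ligand and leaves 44.0 mM for the complex.

**Minutes.** In Wednesday's flask the starting complex has, by the forward first exchange with the ligand as charged, a half-life of 3.72 min, of like size to the run, so the first exchange is expected to stand part way at the end. In Wednesday's flask the complex with one exchanged has, by the forward second exchange with the concentrations as charged, a half-life of 31 min, longer than the run.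

**The ratio.** Both exchanges use the same incoming ligand, so dividing the rate of the second by that of the first removes ligand and time. What remains is the selectivity factor 8.41, the rate constant of the first exchange over that of the second. With m the fraction of starting complex left and s the factor, and the ways back dropped, the complex with one exchanged stands at (m^(1/s) − m)/(1 − 1/s) of the charge, however the ligand went in, so long as the starting complex is charged at the start.

**Own reckoning.** Second-order loss with both partners running down leaves 59.0 % of the starting complex in Wednesday's flask, and the factor then gives 39.6 %. Saturday's flask feeds the starting complex itself, so this curve is not reckoned for it. In Monday's and Thursday's flasks the dosed incoming ligand spends on average 2.50 min in the flask. Scaling the loss roughly by that time leaves 71.9 % and gives 27.5 %, less than Wednesday's.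

**Forecast, result.** The forecast, holding that “reverse steps are negligible”, named Wednesday's, with 29.2 % for Monday's, 29.1 % for Saturday's, 28.9 % for Thursday's and 39.3 % for Wednesday's. The simulation gives 29.2 %, 29.2 %, 28.9 % and 39.3 % in that order, so Wednesday's comes out highest, against the reckoned 27.5 % for Monday's and Thursday's and 39.6 % for Wednesday's.

**One curve.** In Thursday's flask the second exchange relaxes, both ways together, with a half-life of 32.5 min at the end, longer than the 4.0 min of the run, and the starting complex left at the end is 59 % in Wednesday's flask and 70 % in Monday's. At those levels the factor 8.41 gives 39.6 % and 29.3 %, and for Thursday's flask left until 15 min, with 35.0 % of the starting complex left, it gives 60.5 %, where that flask holds 60.4 %.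

Its constants come from no measurement; no experiment stands behind them.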